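The runs come from a simulation for an exercise, noise included.

The examiner begins with the charge of solid X and how it reaches the solution, where it is counted as Q and is turned into Z by L.

| setting | epsilon | zeta | flask |
|---|---|---|---|
| X | 10 mM | 15 mM | 20 mM |
| J | 0.035 mol% | 0.035 mol% | 0.035 mol% |
| remark | run made earlier | run made earlier |  |
| time |  |  | 40 min |

| run | time / min | Z / % | Q / % |
|---|---|---|---|
| epsilon | 3.00 | 1.2 | 16.6 |
| epsilon | 8.00 | 12.6 | 22.4 |
| epsilon | 15.0 | 37.9 | 19.2 |
| epsilon | 40.0 | 30.6 | 3.2 |
| zeta | 5.00 | 5.2 | 12.7 |
| zeta | 15.0 | 27.5 | 11.5 |
| zeta | 25.0 | 41.2 | 10.0 |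
| zeta | 40.0 | 37.9 | 3.5 |

(each reading ± 1 percentage point)

- given per volume of solution although it is solid: X
- reactions considered so far: Q + L -> Z + L; X <-> Q; Z <-> E; J -> L
- at the start none of X is in solution
- Q means what is dissolved; the solid is not counted in it

- Saturday's: doubling the dissolution coefficient of X, all else as stated
- Monday's: doubling the amount of J, all else as stated
- Thursday's: doubling the solubility of X, all else as stated

* Z at 40 min, in percent of the X charged
* concentration of Q in solution at 20 min, in percent of saturation
* the change that raises the amount of Z at 40 min, in percent of the X charged most ("none" if none brings more than 2 percentage points) (Saturday's / Monday's / Thursday's / none)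
* amount of Z at 40 min, in percent of the X charged, after Saturday's

**How fast does X dissolve?** The first readings of Q plus Z, with E unread, give 0.593 mM min⁻¹ in the epsilon run and 0.537 mM min⁻¹ in the zeta run. Zeta's rate, read at the greater charge, is lower than epsilon's, so I treat dissolution as a zero-order feed, v = 0.565 mM min⁻¹.

**What do you carry forward?** The dissolution time τ, 35.4 min in this flask, which is the charge of X divided by v. The same division gives 17.7 min for epsilon and 26.5 min for zeta.

**And Z?** The highest Z readings are 37.9% at 15.0 min in epsilon and 41.2% at 25.0 min in zeta. Both were taken before the run's τ. My first answer for this flask is therefore zeta's top.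

**But you read at 40 min, not at τ.** Then I go round once more. In this flask 40 min comes 4.60 min after τ. Zeta lost 3.3 percentage points over its last 15.0 min, and at that pace I commit to 40.2%.

**And Saturday's?** I take doubling the coefficient to double v, so τ falls to 17.7 min, half of its present value, which is epsilon's τ. I take equal τ at equal time to mean equal percent Z, and so expect epsilon's reading of 30.6%. I take Thursday's to raise the feed too and Monday's to leave it alone, so I answer none. τ says nothing about Q against saturation.

The forecast gave 41%, 28% of saturation, Monday's and 41%, holding that “Doubling J lowers Q and speeds conversion while solid still feeds”. The simulation gives 41.3%, 11.9% of saturation at 20 min, and best none: Saturday's −12 points, Monday's 1 point, Thursday's −13 points, with 29.1% after Saturday's.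

    Q + L → Z + L, rate k1*[Q]^2.5*[L]/(1 + ([Q]/Kh1)^2.5) (9.42 mM, k = 2.13 × 10⁷ M⁻²·⁵ s⁻¹)
    X ⇌ Q, rate k2*(cs2 - [Q]) while solid is left; crystals form when [Q] > cs2 (solubility = 12.0 mM, k = 0.0468 min⁻¹)
    Z ⇌ E (K = 4.19, k = 0.0666 min⁻¹)
    J → L (k = 0.0679 min⁻¹)

This flask still holds 1.15% of its X as solid at 40.0 min, so its dissolving outlasts τ. The neighbour flask, charged with 5.0 mM of X at the same loading, has τ = 8.85 min. Its reading at 40 min comes 31.1 min after that. The straight line through zeta's 37.9% and epsilon's 30.6%, taken against τ, reaches 23.3% there. The neighbour flask holds 26.8% Z at 40 min.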